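**Retrosynthetic overview**

1. Ring numbering: C1 and C5 are the gem-diprenyl carbons, C6 the ketone between them, C2 and C4 the carbonyl and enol carbons, C3 the ring carbon that carries the isobutyryl group. The strategy rests on C3: it is the only ring carbon without prenyl groups and is bonded to three acyl-type carbons (C2, C4 and the side-chain C=O), so it is a triacylmethane carbon. The other five ring atoms C2-C1-C6-C5-C4 form a symmetric 2,2,4,4-tetraprenyl-3-oxoglutarate.
2. Cutting C2-C3 and C3-C4 ([5+1]) gives 3-methylbutan-2-one, whose CH3 becomes C3, and dimethyl 2,2,4,4-tetraprenyl-3-oxopentanedioate. The single six-membered carbocycle closes in this last step by Claisen and then Dieckmann acylation.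
3. The diester goes back to dimethyl 3-oxopentanedioate and four prenyl bromide, through two rounds of enolate C-alkylation (C2 and C4 first, then the two quaternary centres).
4. Ring order: one ring only, formed last; the target has no stereocentre.

Key step: step 3

Remark on the chemistry: colupone is achiral and exists as rapidly interconverting enol tautomers, of which the target SMILES shows one. Prenyl means 3-methylbut-2-en-1-yl throughout.

**Route**

Step 1
Reactants: 1 dimethyl 3-oxopentanedioate; 2 prenyl bromide (1-bromo-3-methylbut-2-ene)
Product: 4 dimethyl 2,4-bis(3-methylbut-2-en-1-yl)-3-oxopentanedioate (meso/racemic mixture), via mono-prenyl diester 3 (not isolated)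
Conditions: 2 (2.2 equiv), K2CO3 (3 equiv), acetone, 0 °C to 45 °C
Reagents that add atoms: none
Why: Enolate C-alkylation (SN2) of a doubly activated 1,3-dicarbonyl with a soft allylic bromide, in which the still unsubstituted α-CH2 of 3 is the more acidic and less hindered site so that the second prenyl group should enter at C4; the two new stereocentres are not controlled and are erased in step 2, and any 2,2-di- or triprenylated material converges on the same product there.

Step 2
Reactants: 4 dimethyl 2,4-bis(3-methylbut-2-en-1-yl)-3-oxopentanedioate; 2 prenyl bromide
Product: 6 dimethyl 2,2,4,4-tetrakis(3-methylbut-2-en-1-yl)-3-oxopentanedioate, via triprenyl diester 5 (not isolated)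
Conditions: NaH (2.6 equiv), THF, 0 °C; 2 (2.8 equiv), nBu4NI (10 mol %), 0 °C to 50 °C
Reagents that add atoms: none
Why: Irreversible deprotonation of each remaining α-CH by NaH followed by SN2 C-alkylation of the chelated sodium β-keto ester enolate, with iodide catalysis making the electrophile softer and THF keeping the ion pair tight, both of which favour C- over O-prenylation; both stereocentres of 4 become achiral quaternary carbons.

Step 3
Reactants: 6 dimethyl 2,2,4,4-tetrakis(3-methylbut-2-en-1-yl)-3-oxopentanedioate; 7 3-methylbutan-2-one
Product: 11 colupone (3-hydroxy-2-(2-methylpropanoyl)-4,4,6,6-tetrakis(3-methylbut-2-en-1-yl)cyclohex-2-ene-1,5-dione), via lithium enolate 8 (not isolated), via open-chain diketone 9 (not isolated), via lithium triketonate 10 (not isolated)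
Conditions: 7 (3.0 equiv), LiN(iPr)2 (3.1 equiv), THF, −78 °C; 6 (1.0 equiv) added, −78 °C to rt, then 50 °C; 1 M aq HCl, 0 °C
Reagents that add atoms: none
Why: Crossed Claisen condensation followed by Dieckmann cyclisation: the methyl-side lithium enolate 8 adds to one ester carbonyl of 6 and expels methoxide to form C2-C3, and the β-diketone 9 is deprotonated at C3 at once by a second equivalent of 8, which is why three equivalents are used. The diketonate carbon C3 then attacks the second ester to form C3-C4, a 6-exo-trig closure of the only ring (enolexo with respect to the side-chain enolate C3=C(OLi)iPr, the 6-enolendo mode through C3=C2 being allowed as well), helped by the gem-diprenyl groups at C1 and C5 (Thorpe-Ingold effect). Loss of the second methoxide and a last deprotonation give the triketonate 10, the thermodynamic sink that should pull the reversible events (O-acylation, self-aldol addition of 8) forward, and cold dilute acid then releases 11. The closest known reaction types are the base-mediated condensation of methyl ketones with dialkyl phthalates to 2-acylindane-1,3-diones and the Claisen acylation of pinacolone with methyl pivalate, which show double acylation of one methyl carbon and enolate attack on an α-quaternary ester. No stereocentre is formed, since 11 is achiral. Two selectivities are needed: methyl over methine deprotonation of 7, secured by LiN(iPr)2 at −78 °C and backed by the fact that methine acylation cannot end in a stabilised enolate and stays reversible; and attack on the ester carbonyls and not on the C6 ketone, secured because C6 lies between two quaternary carbons whereas each ester has only one and is activated by lithium chelation to the β-carbonyl.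

**Compound list**

1 | dimethyl 3-oxopentanedioate | COC(=O)CC(=O)CC(=O)OC | starting material
2 | prenyl bromide (1-bromo-3-methylbut-2-ene) | CC(C)=CCBr | starting material
3 | dimethyl 2-(3-methylbut-2-en-1-yl)-3-oxopentanedioate (racemic, not isolated) | COC(=O)C(CC=C(C)C)C(=O)CC(=O)OC | intermediate
4 | dimethyl 2,4-bis(3-methylbut-2-en-1-yl)-3-oxopentanedioate (meso/racemic mixture) | COC(=O)C(CC=C(C)C)C(=O)C(CC=C(C)C)C(=O)OC | intermediate
5 | dimethyl 2,2,4-tris(3-methylbut-2-en-1-yl)-3-oxopentanedioate (racemic, not isolated) | COC(=O)C(CC=C(C)C)(CC=C(C)C)C(=O)C(CC=C(C)C)C(=O)OC | intermediate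
6 | dimethyl 2,2,4,4-tetrakis(3-methylbut-2-en-1-yl)-3-oxopentanedioate | COC(=O)C(CC=C(C)C)(CC=C(C)C)C(=O)C(CC=C(C)C)(CC=C(C)C)C(=O)OC | intermediate
7 | 3-methylbutan-2-one | CC(=O)C(C)C | starting material
8 | lithium 3-methylbut-1-en-2-olate (kinetic enolate of 7, not isolated) | C=C(O[Li])C(C)C | intermediate
9 | methyl 8-methyl-2,2,4,4-tetrakis(3-methylbut-2-en-1-yl)-3,5,7-trioxononanoate (present as its lithium enolate, not isolated) | COC(=O)C(CC=C(C)C)(CC=C(C)C)C(=O)C(CC=C(C)C)(CC=C(C)C)C(=O)CC(=O)C(C)C | intermediate
10 | lithium triketonate of colupone (not isolated) | CC(C)=CCC1(CC=C(C)C)C(=O)C(C(=O)C(C)C)=C(O[Li])C(CC=C(C)C)(CC=C(C)C)C1=O | intermediate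
11 | colupone | CC(C)=CCC1(CC=C(C)C)C(=O)C(C(=O)C(C)C)=C(O)C(CC=C(C)C)(CC=C(C)C)C1=O | target

Total step count: 3
Longest linear sequence: 3 steps (1 to 4 to 6 to 11)

**Steps most likely to fail**

Step 3 (key step). Addition of enolate 8 to the α-quaternary ester carbonyls of 6 may be too slow. Self-aldol condensation of 7, retro-Claisen scission of 6 at C6, or a second intermolecular Claisen at the far ester of 9 could then take over before the ring closes. The fallback takes the ring from an aromatic precursor and does not build it. It draws on prenyl bromide 2 as its only compound from the route. Phloroglucinol would be acylated with isobutyryl chloride (AlCl3, nitrobenzene-CH2Cl2, Friedel-Crafts) to 2-methyl-1-(2,4,6-trihydroxyphenyl)propan-1-one (phlorisobutyrophenone) F1. F1 would be C-prenylated three times with dearomatisation (2, NaOMe, MeOH, −10 °C to rt) to colupulone F2. The sodium salt of F2 (NaH, toluene, 0 °C to rt) would then be alkylated once more with 2 at the one enolic ring carbon that still bears a single prenyl group. This gives colupone directly, so the fallback returns to the route at 11. O-prenylated and under-alkylated material would have to be separated by chromatography.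

Step 2. O-prenylation of the hindered, fully substituted enolate, or stalling at the triprenyl stage, may occur when the two quaternary centres are formed. The fallback replaces the SN2 alkylation by π-allyl palladium chemistry (Tsuji-Trost) and sets out from 4. The sodium enolate of 4 (NaH, THF) would be treated with prenyl acetate and Pd(PPh3)4 (5 mol %, zerovalent palladium) at rt to 60 °C, in two rounds in one flask. The stabilised enolate should attack the unsubstituted terminus of the prenyl palladium complex, which gives the linear prenyl group. Any prenyl enol ether is re-ionised by the catalyst and fed back to C-alkylation. The sequence passes through 5 and returns to the route at 6. It makes no compound outside the list (F0).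

Step 1. Base-induced self-condensation of 1, and uneven alkylation before both α-carbons carry a prenyl group, may lower the throughput. The fallback assembles the 3-oxoglutarate from two malonate halves and sets out from prenyl bromide 2. Dimethyl malonate would be alkylated with 2 (NaOMe, MeOH) to dimethyl 2-(3-methylbut-2-en-1-yl)propanedioate F3. F3 would be half-saponified (KOH, 1 equiv, MeOH, then cold dilute acid) to 2-(methoxycarbonyl)-5-methylhex-4-enoic acid F4. Half of F4 would be activated with 1,1'-carbonyldiimidazole (THF, rt) to the acyl imidazolide F5 and combined with the magnesium salt of the other half (MgCl2, Et3N, MeCN-THF, rt to 40 °C). Decarboxylative Claisen condensation of the Masamune-Brooks type should then give the 2,4-diprenyl-3-oxoglutarate, so the fallback returns to the route at 4.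

**Further compounds**

F1 | step 3 | 2-methyl-1-(2,4,6-trihydroxyphenyl)propan-1-one (phlorisobutyrophenone) | CC(C)C(=O)c1c(O)cc(O)cc1O
F2 | step 3 | colupulone (3,5-dihydroxy-2-(2-methylpropanoyl)-4,6,6-tris(3-methylbut-2-en-1-yl)cyclohexa-2,4-dien-1-one) | CC(C)C(=O)C1=C(O)C(CC=C(C)C)=C(O)C(CC=C(C)C)(CC=C(C)C)C1=O
F0 | step 2 | none | none
F3 | step 1 | dimethyl 2-(3-methylbut-2-en-1-yl)propanedioate | COC(=O)C(CC=C(C)C)C(=O)OC
F4 | step 1 | 2-(methoxycarbonyl)-5-methylhex-4-enoic acid (racemic) | COC(=O)C(CC=C(C)C)C(O)=O
F5 | step 1 | methyl 2-(1H-imidazole-1-carbonyl)-5-methylhex-4-enoate (racemic) | COC(=O)C(CC=C(C)C)C(=O)n1ccnc1
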